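**Retrosynthetic overview**
1. Target 13 comes from silyl ether 12 by desilylation; the aryl ketone of 12 comes from benzylic carbinol 11 by oxidation.
2. The oxolane ring (formed second) is closed by 5-exo-tet etherification of triol 9: the veratryl carbinol oxygen displaces a primary tosylate, so the benzylic C–O bond is never broken.
3. Triol 9 comes from reduction of aldol lactone 8, made from lactone 5 and 3,4,5-trimethoxybenzaldehyde 6 (aroyl carbon attached trans).
4. Key disconnection: the γ-butyrolactone 5 (formed first) comes from a carbene-catalysed homoenolate annulation. The β-carbon of enal 3 attacks the carbonyl carbon of veratraldehyde 4, making the C2–C3 bond and both permanent stereocentres (cis) in one step.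
5. Enal 3 comes from cross-metathesis of allyl silyl ether 1 with crotonaldehyde 2.

Assumption: the SMILES is read as (2S,3S,4R), i.e. aryl and hydroxymethyl cis and aroyl trans to both; the antipode of the triazolium catalyst that gives (4S,5S)-5 is fixed by a test run.

**Step 1**
Reactants: 1 allyloxy(tert-butyl)dimethylsilane; 2 (E)-but-2-enal
Product: 3 (E)-4-[(tert-butyldimethylsilyl)oxy]but-2-enal
Conditions: second-generation Hoveyda–Grubbs catalyst RuCl2(=CH-C6H4-2-OiPr)(H2IMes) (2 mol%), CH2Cl2, 40 °C, crotonaldehyde in threefold excess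
Reagents that add atoms: none
Why: Olefin cross-metathesis of a terminal allyl ether with an enal favours the cross product, gives the E-enal under thermodynamic control and loses propene; no stereocentre is formed.

**Step 2**
Reactants: 3 (E)-4-[(tert-butyldimethylsilyl)oxy]but-2-enal; 4 veratraldehyde
Product: 5 (4S,5S)-4-{[(tert-butyldimethylsilyl)oxy]methyl}-5-(3,4-dimethoxyphenyl)oxolan-2-one
Conditions: 2-mesityl-5a,10b-dihydro-4H,6H-indeno[2,1-b][1,2,4]triazolo[4,3-d][1,4]oxazin-2-ium chloride (single antipode, 10 mol%), DBU (10 mol%), LiCl (Lewis acid additive, recovered unchanged), 4 Å MS, THF, 25 °C, aryl aldehyde in threefold excess, enal added by syringe pump over 8 h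
Reagents that add atoms: none
Why: Proposed new method: the carbene adds to the aldehyde of the enal and, after proton transfer, makes the β-carbon nucleophilic (homoenolate equivalent) so that it attacks the carbonyl carbon of veratraldehyde, and the new alkoxide then closes the lactone on the activated acyl carbon and frees the catalyst, so that every atom of both partners ends up in the lactone; the aminoindanol backbone blocks one face of the β-carbon and so sets C4 as S, the compact hydrogen-bonded transition state places aryl and silyloxymethyl cis and so sets C5 as S (expected cis:trans about 4:1, separable), and slow addition of the enal to excess LiCl-activated aryl aldehyde holds back enal self-annulation; the closest known reaction type is the carbene-catalysed homoenolate annulation of enals with aryl aldehydes to cis-γ-butyrolactones (racemic with achiral imidazolylidenes), together with the highly enantioselective homoenolate annulations of this triazolium with enones and ketimines.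

**Step 3**
Reactants: 5 (4S,5S)-4-{[(tert-butyldimethylsilyl)oxy]methyl}-5-(3,4-dimethoxyphenyl)oxolan-2-one; 6 3,4,5-trimethoxybenzaldehyde
Product: 8 (3S,4S,5S)-4-{[(tert-butyldimethylsilyl)oxy]methyl}-5-(3,4-dimethoxyphenyl)-3-[hydroxy(3,4,5-trimethoxyphenyl)methyl]oxolan-2-one (carbinol epimer mixture), via lithium enolate 7 (not isolated)
Conditions: LiN(iPr)2 (1.1 equiv), THF, −78 °C; then the trimethoxy aryl aldehyde (1.2 equiv), −78 °C; AcOH quench, −78 °C
Reagents that add atoms: none
Why: Lactone enolate aldol addition; the aldehyde approaches the face opposite the cis silyloxymethyl and aryl groups, which sets C3 as S (trans to the silyloxymethyl group), and the carbinol configuration is irrelevant because it is oxidised in step 6.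

**Step 4**
Reactants: 8 (3S,4S,5S)-aldol lactone
Product: 9 (1S,2S,3R)-2-{[(tert-butyldimethylsilyl)oxy]methyl}-1-(3,4-dimethoxyphenyl)-3-(hydroxymethyl)-4-(3,4,5-trimethoxyphenyl)butane-1,4-diol (C4 epimer mixture)
Conditions: LiBH4 (3 equiv), THF, 0 °C to 25 °C; aqueous NH4Cl work-up
Reagents that add atoms: none
Why: Hydride reduction of the lactone to the diol leaves the silyl ether, the aryl ethers and all stereocentres untouched.

**Step 5**
Reactants: 9 (1S,2S,3R)-triol
Product: 11 (2S,3S,4R)-3-{[(tert-butyldimethylsilyl)oxy]methyl}-2-(3,4-dimethoxyphenyl)-4-[hydroxy(3,4,5-trimethoxyphenyl)methyl]oxolane (carbinol epimer mixture), via primary tosylate 10 (not isolated)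
Conditions: TsCl (1.1 equiv), pyridine, 0 °C; then 50 °C
Reagents that add atoms: none
Why: Selective sulfonylation of the only primary hydroxyl is followed by 5-exo-tet Williamson etherification by the veratryl carbinol oxygen (oxetane closure by the other carbinol is far slower); no bond to a stereocentre is broken, so C2 stays S and the 2,3-cis relationship is kept.

**Step 6**
Reactants: 11 (2S,3S,4R)-oxolane carbinol
Product: 12 (2S,3S,4R)-3-{[(tert-butyldimethylsilyl)oxy]methyl}-2-(3,4-dimethoxyphenyl)-4-(3,4,5-trimethoxybenzoyl)oxolane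
Conditions: Dess–Martin periodinane (1.3 equiv), CH2Cl2, 0 °C to 25 °C
Reagents that add atoms: none
Why: Dess–Martin oxidation of the secondary benzylic alcohol gives the aryl ketone and merges both carbinol epimers; C4, now α to the ketone, already has the favoured configuration trans to the C3 substituent, so enolisation cannot erode it.

**Step 7**
Reactants: 12 (2S,3S,4R)-silyl ether ketone
Product: 13 (2S,3S,4R)-2-(3,4-dimethoxyphenyl)-3-(hydroxymethyl)-4-(3,4,5-trimethoxybenzoyl)oxolane (target)
Conditions: HF·pyridine, pyridine, THF, 0 °C to 25 °C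
Reagents that add atoms: none
Why: Fluoride-driven desilylation under buffered, non-basic conditions frees the primary alcohol without ring-opening β-elimination or epimerisation of the keto oxolane.

**Compound list**
1 | allyloxy(tert-butyl)dimethylsilane | C=CCO[Si](C)(C)C(C)(C)C | starting material
2 | (E)-but-2-enal (crotonaldehyde) | C/C=C/C=O | starting material
3 | (E)-4-[(tert-butyldimethylsilyl)oxy]but-2-enal | O=C/C=C/CO[Si](C)(C)C(C)(C)C | intermediate
4 | 3,4-dimethoxybenzaldehyde (veratraldehyde) | COc1ccc(C=O)cc1OC | starting material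
5 | (4S,5S)-4-{[(tert-butyldimethylsilyl)oxy]methyl}-5-(3,4-dimethoxyphenyl)oxolan-2-one (cis) | COc1ccc([C@H]2OC(=O)C[C@H]2CO[Si](C)(C)C(C)(C)C)cc1OC | intermediate
6 | 3,4,5-trimethoxybenzaldehyde | COc1cc(C=O)cc(OC)c1OC | starting material
7 | lithium enolate of 5 | [Li+].COc1ccc([C@H]2OC([O-])=C[C@H]2CO[Si](C)(C)C(C)(C)C)cc1OC | intermediate
8 | (3S,4S,5S)-4-{[(tert-butyldimethylsilyl)oxy]methyl}-5-(3,4-dimethoxyphenyl)-3-[hydroxy(3,4,5-trimethoxyphenyl)methyl]oxolan-2-one, carbinol epimer mixture | COc1ccc([C@H]2OC(=O)[C@H](C(O)c3cc(OC)c(OC)c(OC)c3)[C@H]2CO[Si](C)(C)C(C)(C)C)cc1OC | intermediate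
9 | (1S,2S,3R)-2-{[(tert-butyldimethylsilyl)oxy]methyl}-1-(3,4-dimethoxyphenyl)-3-(hydroxymethyl)-4-(3,4,5-trimethoxyphenyl)butane-1,4-diol, C4 epimer mixture | COc1ccc([C@@H](O)[C@H](CO[Si](C)(C)C(C)(C)C)[C@H](CO)C(O)c2cc(OC)c(OC)c(OC)c2)cc1OC | intermediate
10 | primary 4-methylbenzenesulfonate of 9 (tosylate on the CH2OH group) | COc1ccc([C@@H](O)[C@H](CO[Si](C)(C)C(C)(C)C)[C@H](COS(=O)(=O)c2ccc(C)cc2)C(O)c2cc(OC)c(OC)c(OC)c2)cc1OC | intermediate
11 | (2S,3S,4R)-3-{[(tert-butyldimethylsilyl)oxy]methyl}-2-(3,4-dimethoxyphenyl)-4-[hydroxy(3,4,5-trimethoxyphenyl)methyl]oxolane, carbinol epimer mixture | COc1ccc([C@H]2OC[C@H](C(O)c3cc(OC)c(OC)c(OC)c3)[C@H]2CO[Si](C)(C)C(C)(C)C)cc1OC | intermediate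
12 | (2S,3S,4R)-3-{[(tert-butyldimethylsilyl)oxy]methyl}-2-(3,4-dimethoxyphenyl)-4-(3,4,5-trimethoxybenzoyl)oxolane | COc1ccc([C@H]2OC[C@H](C(=O)c3cc(OC)c(OC)c(OC)c3)[C@H]2CO[Si](C)(C)C(C)(C)C)cc1OC | intermediate
13 | (2S,3S,4R)-2-(3,4-dimethoxyphenyl)-3-(hydroxymethyl)-4-(3,4,5-trimethoxybenzoyl)oxolane | COc1ccc([C@H]2OC[C@H](C(=O)c3cc(OC)c(OC)c(OC)c3)[C@H]2CO)cc1OC | target

**Step count**
Total steps: 7. Longest linear sequence: 7 (1 → 3 → 5 → 8 → 9 → 11 → 12 → 13).

**Steps most likely to fail**

Step 2 (homoenolate annulation). The enantioselectivity with a simple aryl aldehyde is unproven, veratraldehyde is an electron-rich and therefore sluggish acceptor so enal self-annulation competes, and the homoenolate could lose silanolate. The fallback sets out from 1 and 4 and comes back at 5. Z-selective olefin cross-metathesis of 1 with allylboronic acid pinacol ester gives (Z)-tert-butyldimethyl{[4-(4,4,5,5-tetramethyl-1,3,2-dioxaborolan-2-yl)but-2-en-1-yl]oxy}silane F1. Chiral phosphoric acid-catalysed allylboration of 4 with it (TRIP antipode chosen by test, toluene, −30 °C; closed chair transition state, Z-geometry gives syn) gives (1S,2S)-2-{[(tert-butyldimethylsilyl)oxy]methyl}-1-(3,4-dimethoxyphenyl)but-3-en-1-ol F2. Hydroboration–oxidation (9-BBN, then NaOH/H2O2) gives (1S,2S)-2-{[(tert-butyldimethylsilyl)oxy]methyl}-1-(3,4-dimethoxyphenyl)butane-1,4-diol F3. Oxidative lactonisation with TEMPO/PhI(OAc)2 then gives 5.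

Step 5 (selective tosylation and ring closure). Sulfonylation may not discriminate cleanly between the primary and the two benzylic hydroxyls, and the silyl ether oxygen could take part. The fallback sets out from 8 and comes back at 11, replacing etherification by lactol deoxygenation. Et3SiCl/imidazole converts 8 into its carbinol triethylsilyl ether F4. iBu2AlH at −78 °C gives the (3S,4S,5S)-oxolan-2-ol (lactol) F5. Et3SiH/BF3·OEt2 at −78 °C reduces the C2 oxocarbenium ion to give (2S,3S,4R)-3-{[(tert-butyldimethylsilyl)oxy]methyl}-2-(3,4-dimethoxyphenyl)-4-[(triethylsilyloxy)(3,4,5-trimethoxyphenyl)methyl]oxolane F6. PPTS in MeOH removes only the triethylsilyl group to give 11.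

Step 3 (lactone aldol). The hindered cis-lactone enolate may react slowly and the adduct can undergo retro-aldol cleavage. The fallback sets out from 5 and comes back at 8. Deprotonation with LiN(SiMe3)2 (2.2 equiv) and Claisen-type C-acylation with 3,4,5-trimethoxybenzoyl chloride gives (3S,4S,5S)-4-{[(tert-butyldimethylsilyl)oxy]methyl}-5-(3,4-dimethoxyphenyl)-3-(3,4,5-trimethoxybenzoyl)oxolan-2-one F7, held trans by equilibration. NaBH4 in MeOH at −20 °C reduces only the ketone to give 8.

**Further compounds**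
F1 | step 2 | (Z)-tert-butyldimethyl{[4-(4,4,5,5-tetramethyl-1,3,2-dioxaborolan-2-yl)but-2-en-1-yl]oxy}silane | CC(C)(C)[Si](C)(C)OC/C=C\CB1OC(C)(C)C(C)(C)O1
F2 | step 2 | (1S,2S)-2-{[(tert-butyldimethylsilyl)oxy]methyl}-1-(3,4-dimethoxyphenyl)but-3-en-1-ol | COc1ccc([C@@H](O)[C@H](CO[Si](C)(C)C(C)(C)C)C=C)cc1OC
F3 | step 2 | (1S,2S)-2-{[(tert-butyldimethylsilyl)oxy]methyl}-1-(3,4-dimethoxyphenyl)butane-1,4-diol | COc1ccc([C@@H](O)[C@H](CO[Si](C)(C)C(C)(C)C)CCO)cc1OC
F4 | step 5 | triethylsilyl ether of 8: (3S,4S,5S)-4-{[(tert-butyldimethylsilyl)oxy]methyl}-5-(3,4-dimethoxyphenyl)-3-[(triethylsilyloxy)(3,4,5-trimethoxyphenyl)methyl]oxolan-2-one | COc1ccc([C@H]2OC(=O)[C@H](C(O[Si](CC)(CC)CC)c3cc(OC)c(OC)c(OC)c3)[C@H]2CO[Si](C)(C)C(C)(C)C)cc1OC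
F5 | step 5 | (3S,4S,5S)-4-{[(tert-butyldimethylsilyl)oxy]methyl}-5-(3,4-dimethoxyphenyl)-3-[(triethylsilyloxy)(3,4,5-trimethoxyphenyl)methyl]oxolan-2-ol (lactol, anomer mixture) | COc1ccc([C@H]2OC(O)[C@H](C(O[Si](CC)(CC)CC)c3cc(OC)c(OC)c(OC)c3)[C@H]2CO[Si](C)(C)C(C)(C)C)cc1OC
F6 | step 5 | (2S,3S,4R)-3-{[(tert-butyldimethylsilyl)oxy]methyl}-2-(3,4-dimethoxyphenyl)-4-[(triethylsilyloxy)(3,4,5-trimethoxyphenyl)methyl]oxolane | COc1ccc([C@H]2OC[C@H](C(O[Si](CC)(CC)CC)c3cc(OC)c(OC)c(OC)c3)[C@H]2CO[Si](C)(C)C(C)(C)C)cc1OC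
F7 | step 3 | (3S,4S,5S)-4-{[(tert-butyldimethylsilyl)oxy]methyl}-5-(3,4-dimethoxyphenyl)-3-(3,4,5-trimethoxybenzoyl)oxolan-2-one | COc1ccc([C@H]2OC(=O)[C@H](C(=O)c3cc(OC)c(OC)c(OC)c3)[C@H]2CO[Si](C)(C)C(C)(C)C)cc1OC
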